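## Analysis of the target

The target is a flavonol, a 4H-chromen-4-one in which the benzenoid ring A is fused to the pyranone ring C and ring B sits on C2. Ring A carries hydroxyl groups on C5 and C7 and 3-methylbut-2-enyl (prenyl) groups on C6 and C8, ring C carries the C3 hydroxyl, and ring B is the benzene ring of a 2,2-dimethyl-2H-chromene joined through its C7. There is no stereocentre and no stereogenic double bond, so the problem is one of connectivity and chemoselectivity only. The sensitive parts are the two prenyl alkenes, each ortho to a phenol and so prone to acid-induced closure to a chroman, the styrene-like C3=C4 bond of the chromene, and the electron-rich flavonol enol, which is oxidised by air in base; hydrogenolysis, strong Lewis acids and electrophilic oxidants are therefore excluded late in the route. The hard part is ring A: all six of its carbons are substituted, and putting two prenyl groups on a phloroglucinol nucleus by alkylation suffers from O-alkylation, over-alkylation and poor positional control. The C3 oxygen must in addition arrive without an oxidation that the alkenes would not survive. The route rests on the substitution pattern of ring A, oxygen on C5, C7 and C8a alternating with carbon on C4a, C6 and C8, which is the pattern of a linear tetracarbonyl chain folded by a Claisen condensation, with the prenyl groups on the two chain methylenes that become C6 and C8 and with C4 as the last carbonyl of the chain.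

## Retrosynthetic reasoning

The last operation is a deprotection. Target 23 is traced back to its 3-O-methoxymethyl ether 22 by cutting the acetal C–O bond at O3. One acid-labile group is thus kept for the final step, and the C3 oxygen is carried through the whole route at its final oxidation level.

Ring C is opened at O1–C2, which takes 22 back through the hemiketal 21 to the open-chain 1,3-diketone 20. The forward reaction is the addition of an ortho phenol of ring A to the ring B ketone, followed by dehydration.

Diketone 20 is cut at C2–C3 into the acylphloroglucinol 12 and the acid chloride 19. C2 is the junction between the A/C half and the B half, so cutting there lets ring B enter as a plain acyl electrophile, while C3 and its protected oxygen are already the terminus of the ketone side chain of 12. Because 12 is symmetric, either ortho oxygen may later become O1. The forward reaction has to acylate the ketone alpha-carbon in the presence of three phenols.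

Ring A is opened at C4a–C8a. This turns 12 into the open-chain triketo ester 11, which is the ring-opened form of the pyrone 10. The cut is made here because formation of this one bond, by Claisen condensation of the only free doubly activated methylene of the chain onto its ester end, gives the alternating oxygen pattern directly. Every substituent of ring A is then already in the chain, and the pyrone serves as a stable, isolable form of the reactive polyketone.

Pyrone 10 is cut between the carbon that becomes C4a and the carbon that becomes C4, giving the 6-methylpyrone 7 and the protected glycolate ester 9. The methyl group of 7 is vinylogously acidic, so the forward step is an acylation of its carbanion. Ester 9 supplies C4, C3 and the C3 oxygen, and comes from methyl glycolate 8.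

Pyrone 7 is opened at its lactone C–O bond to the diketo ester 6. Compound 6 is cut at the acetyl–carbon bond into the keto ester 4 and the acetyl donor 5, and 4 is taken apart at its two allylic C–C bonds into methyl acetoacetate 1 and two equivalents of prenyl bromide 2 by way of 3. Both prenyl groups are thus attached by enolate alkylation at sp3 carbon, where C-alkylation is the normal course.

The B unit 19 is traced through acid 18 to bromide 17 (cut of the aryl–carboxyl bond, with bromine marking C7 of the chromene). The chromene double bond comes from alcohol 16 and ketone 15, and the dihydropyranone ring of 15 is cut at O1–C2 and C2–C3 into the bromo-hydroxyacetophenone 13 and acetone 14. The bromine para to the acetyl group in 13 ends up at C7 of the chromene, as the target requires.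

## Alternatives that were turned down

Alternative 1: Ring C would be cut at C4–C4a and O1–C2, giving the symmetric triol 2,4-bis(3-methylbut-2-enyl)benzene-1,3,5-triol (A1) and the B-unit keto ester ethyl 3-(2,2-dimethyl-2H-chromen-7-yl)-2-(methoxymethoxy)-3-oxopropanoate (A2). In the forward sense the two are fused without solvent at about 240 °C (Mentzer pyrone synthesis). The ester acylates the only free ring carbon of A1, a neighbouring phenol adds to the aryl ketone, and dehydration gives the 3-O-(methoxymethyl) derivative of the target (A3), which is the same compound as 22.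
- For it: this is the most convergent plan. One operation joins both halves and closes ring C, the single free position and the symmetry of A1 leave no regiochemical choice, and the route would be several steps shorter than the chosen one. On step count it is clearly stronger.
- Against it: A1 has to be made by direct two-fold C-prenylation of a bare phloroglucinol nucleus, which is exactly the unselective reaction that makes ring A difficult. At 240 °C the ortho-prenyl phenols of A1 and A3 can close to chromans or undergo sigmatropic and ene-type shifts, the acetal of A2 is at risk, and an alpha-substituted keto ester can react in the Pechmann sense to give an isomeric coumarin-type ring.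
- Comparison: the chosen strategy gives up that brevity for a ring A whose prenyl groups are placed by enolate alkylation and for a sequence in which nothing is heated above about 110 °C.

Alternative 2: Ring A would be cut into a four-carbon piece, 2-(3-methylbut-2-enyl)-3-(triisopropylsilyloxy)cyclobut-2-en-1-one (A4), and a two-carbon piece, the ynol silyl ether triisopropyl[(5-methylhex-4-en-1-yn-1-yl)oxy]silane (A5). On heating in an aromatic hydrocarbon solvent, A4 opens to a vinylketene that adds across the alkyne of A5 in a [2+2] cycloaddition (bonds C8–C8a and C6–C7). The new cyclobutenone opens again and the dienylketene closes by 6π electrocyclisation (bond C4a–C8a). Tautomerisation then gives 2,4-bis(3-methylbut-2-enyl)-3,5-bis(triisopropylsilyloxy)phenol (A6). This is a Danheiser benzannulation.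
- For it: regiochemistry is fixed by the polarisation of ketene and ynol ether, the conditions are neutral, and A6 has one free hydroxyl (the future O1) beside two silylated ones. The chosen route does not achieve that differentiation: all three hydroxyls of 12 are free, and step 13 has to rely on the enolate carbon of a polyanion being more nucleophilic than three phenoxide oxygens.
- Against it: A4 and A5 are each several steps from simple materials, and A6 still lacks C4 and C3. These would have to be attached by acylating the last free position of a pentasubstituted, silylated, prenyl-bearing arene, where Lewis acids threaten both the prenyl groups and the silyl ethers, before any ring C chemistry could begin.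
- Comparison: the chosen strategy is at best equal in regiocontrol and weaker in oxygen differentiation, but it delivers C4 and the oxygenated C3 together with ring A, starts from commodity esters and is shorter overall.

Alternative 3: Here the disconnection lies in the precursor of ring C and not in ring A. The open 1,3-diketone is cut on both sides of C2 into the ring A ketone 1-[2-hydroxy-4,6-bis(methoxymethoxy)-3,5-bis(3-methylbut-2-enyl)phenyl]-2-(methoxymethoxy)ethanone (A7), carbon monoxide (A8) and the aryl bromide 17 of the chosen route. A zerovalent palladium catalyst carrying a wide-bite-angle diphosphine would insert into the C–Br bond of 17, take up A8 and transfer the aroyl group to the enolate of A7 (carbonylative alpha-arylation, bonds C2–C1' and C2–C3). The product is the diketone 1-(2,2-dimethyl-2H-chromen-7-yl)-3-[2-hydroxy-4,6-bis(methoxymethoxy)-3,5-bis(3-methylbut-2-enyl)phenyl]-2-(methoxymethoxy)propane-1,3-dione (A9). A9 is racemic at a labile centre and is formed without closing a ring, so it would still have to be cyclised and dehydrated.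
- For it: bromide 17 is used directly, which saves steps 11 and 12, and two of the three phenols of the ring A partner are capped, so fewer oxygen nucleophiles compete with the enolate than in step 13. On both points this plan is stronger.
- Against it: the plan does not address ring A at all, since A7 would itself come from 12 by selective protection, so it can only replace the end-game. The aroyl-palladium intermediate must choose the hindered alpha-alkoxy enolate carbon over the free ortho phenoxide (O-aroylation) and over four alkenes (Heck-type insertion), and arylation without uptake of A8 competes. Three acetal groups instead of one would have to be removed with acid from a product whose prenyl groups are acid-sensitive.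
- Comparison: the chosen end-game reaches the same kind of diketone by plain acyl transfer from an acid chloride without a transition metal, keeps a single acid-labile group for the last step, and concentrates the risk in the construction of ring A, where the real difficulty of the target lies.

Key step: step 7

Remark on the chemistry: compounds 3, 4, 6, 11 and 20 are drawn as keto forms although they exist as mixtures with their enols (20 also with its cyclic hemiketal 21); their stereocentres, like those of 16 and 21, are labile or are removed again, and the target is achiral. Compound 5 and the common reagents are taken as purchasable.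

## Route

Step 1
Reactants: 1 methyl acetoacetate (1.5 equiv); 2 1-bromo-3-methylbut-2-ene (prenyl bromide)
Product: 3 methyl 2-acetyl-5-methylhex-4-enoate
Conditions: NaH, THF, 0 °C → rt
Reagents that add atoms: none
Why: Acetoacetic ester alkylation: the sodium enolate is alkylated at its doubly activated alpha-carbon by the primary allylic bromide in an SN2 reaction, which keeps the prenyl group linear. The excess of 1 suppresses dialkylation.

Step 2
Reactants: 3 methyl 2-acetyl-5-methylhex-4-enoate; 2 1-bromo-3-methylbut-2-ene
Product: 4 methyl 7-methyl-2-(3-methylbut-2-enyl)-3-oxooct-6-enoate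
Conditions: NaH, THF, 0 °C; n-BuLi, 0 °C; 2, 0 °C → rt; 1 M HCl
Reagents that add atoms: none
Why: Gamma-alkylation of a beta-keto ester dianion: the alpha-position is masked as the sodium enolate, and the more basic terminal carbanion made by n-BuLi is the one alkylated by prenyl bromide. The acetyl methyl of 3 thereby becomes a prenylated methylene.

Step 3
Reactants: 4 methyl 7-methyl-2-(3-methylbut-2-enyl)-3-oxooct-6-enoate; 5 N-methoxy-N-methylacetamide
Product: 6 methyl 2,4-bis(3-methylbut-2-enyl)-3,5-dioxohexanoate
Conditions: NaH, THF, 0 °C; n-BuLi, 0 °C; 5, −78 → 0 °C; 1 M HCl, 0 °C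
Reagents that add atoms: none
Why: C-acylation of a keto ester dianion with a Weinreb amide: the gamma-carbanion adds to the amide and the chelated tetrahedral adduct persists until the quench. The more acidic diketo ester product therefore cannot protonate unreacted dianion or be acylated twice.

Step 4
Reactants: 6 methyl 2,4-bis(3-methylbut-2-enyl)-3,5-dioxohexanoate
Product: 7 4-hydroxy-6-methyl-3,5-bis(3-methylbut-2-enyl)-2H-pyran-2-one
Conditions: DBU (1.2 equiv), toluene, 90 °C; 1 M HCl
Reagents that add atoms: none
Why: Base-mediated lactonisation of a 3,5-diketo ester: the enolate oxygen of the terminal ketone attacks the ester (6-exo-trig acyl substitution), and loss of the alkoxide followed by enolisation gives the 4-hydroxy-2-pyrone. This is the standard entry to 3,5-dialkyl-4-hydroxy-2-pyrones.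

Step 5
Reactants: 8 methyl glycolate
Product: 9 methyl 2-(methoxymethoxy)acetate
Conditions: MOMCl, i-Pr2NEt, CH2Cl2, 0 °C → rt
Reagents that add atoms: chloromethyl methyl ether, COCCl
Why: O-alkylation of a primary alcohol with the highly electrophilic chloromethyl ether under amine base (methoxymethyl protection). The acetal is stable to all the base used up to step 13.

Step 6
Reactants: 7 4-hydroxy-6-methyl-3,5-bis(3-methylbut-2-enyl)-2H-pyran-2-one; 9 methyl 2-(methoxymethoxy)acetate
Product: 10 4-hydroxy-6-[3-(methoxymethoxy)-2-oxopropyl]-3,5-bis(3-methylbut-2-enyl)-2H-pyran-2-one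
Conditions: LiN(iPr)2 (3.2 equiv), THF, −78 °C; 9, −78 → −20 °C; 1 M HCl, 0 °C
Reagents that add atoms: none
Why: Acylation of a 4-hydroxy-6-methyl-2-pyrone dianion with an ester: the first equivalent of base removes the hydroxyl proton and the second the vinylogously acidic methyl proton. The carbanion adds to the alpha-alkoxy ester, which is activated by its inductively withdrawing oxygen, and the third equivalent takes up the acidic methylene of the product.

Step 7
Reactants: 10 4-hydroxy-6-[3-(methoxymethoxy)-2-oxopropyl]-3,5-bis(3-methylbut-2-enyl)-2H-pyran-2-one
Product: 12 2-(methoxymethoxy)-1-[2,4,6-trihydroxy-3,5-bis(3-methylbut-2-enyl)phenyl]ethanone, via magnesium-chelated triketo ester 11 (not isolated)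
Conditions: Mg(OMe)2 (6 equiv), MeOH, reflux, argon; then 1 M HCl, 0 °C
Reagents that add atoms: none
Why: Methoxide delivered from the Lewis-acidic magnesium centre adds to the lactone carbonyl of 10 and opens the ring to the triketo ester 11, which is held as a magnesium chelate of its enolised 1,3-dicarbonyl units. In 11 the former side-chain methylene (future C4a) is the only methylene that is both unsubstituted and flanked by two carbonyl groups; its enolate attacks the ester carbon (future C8a) in a Dieckmann-type Claisen condensation, a 6-exo-trig closure of ring A, and loss of methoxide gives a cyclohexane-1,3,5-trione that tautomerises irreversibly to the aromatic triol 12. The closest known reaction type is the Mg(OMe)2-mediated conversion of 4-hydroxy-6-(2-oxoalkyl)-2-pyrones and of 3,5,7-triketo esters into acylphloroglucinols. No stereocentre is formed, and the labile centres of 11 disappear on aromatisation. The selectivity needed is Claisen against aldol folding: attack of the ester alpha-carbon on the side-chain ketone would create a quaternary carbon bearing both the ester and a prenyl group, which cannot aromatise and reverts by retro-aldol. The one aldol that the prenyl groups do not block, closure of the alkoxy-substituted terminal methylene onto the central ketone, is disfavoured because that methylene is activated by one carbonyl only and is not deprotonated by methoxide, while the central ketone lies between two prenylated carbons and is tied up in the chelate. Chelation also protects the polyketone against retro-Claisen cleavage and makes the magnesium salt of 12 the thermodynamic sink. Because both prenyl groups were attached to sp3 carbon in steps 1 and 2, ring A appears fully substituted and no aromatic prenylation is needed.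

Step 8
Reactants: 13 1-(4-bromo-2-hydroxyphenyl)ethanone; 14 acetone (5 equiv)
Product: 15 7-bromo-2,2-dimethylchroman-4-one
Conditions: pyrrolidine (0.3 equiv), MeOH, 60 °C
Reagents that add atoms: none
Why: Kabbe chromanone synthesis: a pyrrolidine-mediated crossed aldol condensation between the acetyl group of 13 and acetone gives the beta,beta-dimethyl enone with loss of water. Conjugate addition of the ortho phenol (6-endo-trig oxa-Michael) then closes the dihydropyranone, with the bromine para to the former acetyl carbon and hence at C7.

Step 9
Reactants: 15 7-bromo-2,2-dimethylchroman-4-one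
Product: 16 7-bromo-2,2-dimethylchroman-4-ol (racemic)
Conditions: NaBH4, MeOH, 0 °C
Reagents that add atoms: none
Why: Hydride reduction of an aryl ketone. The carbinol centre is formed as a racemate, which is irrelevant because it is removed in step 10.

Step 10
Reactants: 16 7-bromo-2,2-dimethylchroman-4-ol
Product: 17 7-bromo-2,2-dimethyl-2H-chromene
Conditions: p-TsOH·H2O (5 mol %), toluene, reflux, Dean–Stark
Reagents that add atoms: none
Why: Acid-catalysed E1 dehydration through the benzylic cation, which is stabilised by the ortho ring oxygen. Conjugation of the new alkene with the arene and azeotropic removal of water drive the reaction.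

Step 11
Reactants: 17 7-bromo-2,2-dimethyl-2H-chromene
Product: 18 2,2-dimethyl-2H-chromene-7-carboxylic acid
Conditions: n-BuLi, THF, −78 °C; CO2; 1 M HCl
Reagents that add atoms: carbon dioxide, O=C=O
Why: Lithium–bromine exchange at −78 °C is much faster than any addition to the chromene alkene, and the aryllithium is carboxylated by carbon dioxide.

Step 12
Reactants: 18 2,2-dimethyl-2H-chromene-7-carboxylic acid
Product: 19 2,2-dimethyl-2H-chromene-7-carbonyl chloride
Conditions: (COCl)2, DMF (cat.), CH2Cl2, 0 °C → rt
Reagents that add atoms: oxalyl chloride, O=C(Cl)C(Cl)=O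
Why: DMF-catalysed (Vilsmeier-type) conversion of the acid into its chloride under mild anhydrous conditions. The chromene alkene, deactivated by the para acyl group, should not add the hydrogen chloride evolved at this temperature.

Step 13
Reactants: 12 2-(methoxymethoxy)-1-[2,4,6-trihydroxy-3,5-bis(3-methylbut-2-enyl)phenyl]ethanone; 19 2,2-dimethyl-2H-chromene-7-carbonyl chloride (1.0 equiv)
Product: 20 1-(2,2-dimethyl-2H-chromen-7-yl)-2-(methoxymethoxy)-3-[2,4,6-trihydroxy-3,5-bis(3-methylbut-2-enyl)phenyl]propane-1,3-dione
Conditions: LiN(SiMe3)2 (5 equiv), THF, −78 °C; 19, −78 °C → rt; 1 M HCl, 0 °C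
Reagents that add atoms: none
Why: C-acylation of the lithium polyanion of a polyhydroxyaryl ketone with an aroyl chloride, a crossed Claisen entry to the 1,3-diketone of a Baker–Venkataraman sequence: four equivalents of base give the triphenoxide enolate, whose carbon is its most nucleophilic site, and the fifth takes up the acidic proton of the product so that it cannot quench unreacted enolate. An aroyl group that lands on an ortho oxygen is carried to the same carbon by acyl migration under the excess base, and because 12 is symmetric only one diketone can form.

Step 14
Reactants: 20 1-(2,2-dimethyl-2H-chromen-7-yl)-2-(methoxymethoxy)-3-[2,4,6-trihydroxy-3,5-bis(3-methylbut-2-enyl)phenyl]propane-1,3-dione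
Product: 22 2-(2,2-dimethyl-2H-chromen-7-yl)-5,7-dihydroxy-3-(methoxymethoxy)-6,8-bis(3-methylbut-2-enyl)-4H-chromen-4-one, via 2-hydroxychromanone hemiketal 21 (not isolated)
Conditions: NaOAc, AcOH, 80 °C, argon
Reagents that add atoms: none
Why: Cyclodehydration of a 1-(2-hydroxyaryl)-1,3-diketone, the ring-closing stage of the Baker–Venkataraman and Allan–Robinson flavone syntheses: one of the two equivalent ortho phenols adds to the chromenyl ketone (6-exo-trig) to give hemiketal 21. Acid-assisted loss of water through the oxocarbenium ion stabilised by O1 and ring B, then loss of the C3 proton, gives the aromatic pyranone. Buffered acetic acid is chosen because it is too weak to cleave the acetal or to protonate the prenyl alkenes at this temperature.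

Step 15
Reactants: 22 2-(2,2-dimethyl-2H-chromen-7-yl)-5,7-dihydroxy-3-(methoxymethoxy)-6,8-bis(3-methylbut-2-enyl)-4H-chromen-4-one
Product: 23 target
Conditions: 2 M HCl (aq.), MeOH/THF, 40 °C
Reagents that add atoms: none
Why: Acid-catalysed acetal exchange transfers the methoxymethyl group to methanol and frees the 3-hydroxyl. Dilute acid at moderate temperature is used because protonation of the acetal oxygen is much faster than protonation of the trisubstituted alkenes.

## Compound list

1 | methyl acetoacetate | COC(=O)CC(C)=O | starting material
2 | 1-bromo-3-methylbut-2-ene (prenyl bromide) | CC(C)=CCBr | starting material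
3 | methyl 2-acetyl-5-methylhex-4-enoate (racemic, labile centre) | COC(=O)C(CC=C(C)C)C(C)=O | intermediate
4 | methyl 7-methyl-2-(3-methylbut-2-enyl)-3-oxooct-6-enoate (racemic, labile centre) | COC(=O)C(CC=C(C)C)C(=O)CCC=C(C)C | intermediate
5 | N-methoxy-N-methylacetamide | CC(=O)N(C)OC | starting material
6 | methyl 2,4-bis(3-methylbut-2-enyl)-3,5-dioxohexanoate (mixture of stereoisomers and enols) | COC(=O)C(CC=C(C)C)C(=O)C(CC=C(C)C)C(C)=O | intermediate
7 | 4-hydroxy-6-methyl-3,5-bis(3-methylbut-2-enyl)-2H-pyran-2-one | Cc1oc(=O)c(CC=C(C)C)c(O)c1CC=C(C)C | intermediate
8 | methyl glycolate | OCC(=O)OC | starting material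
9 | methyl 2-(methoxymethoxy)acetate | COCOCC(=O)OC | intermediate
10 | 4-hydroxy-6-[3-(methoxymethoxy)-2-oxopropyl]-3,5-bis(3-methylbut-2-enyl)-2H-pyran-2-one | O=c1oc(CC(=O)COCOC)c(CC=C(C)C)c(O)c1CC=C(C)C | intermediate
11 | methyl 8-(methoxymethoxy)-2,4-bis(3-methylbut-2-enyl)-3,5,7-trioxooctanoate, present as its magnesium chelate (not isolated; labile centres) | COCOCC(=O)CC(=O)C(CC=C(C)C)C(=O)C(CC=C(C)C)C(=O)OC | intermediate
12 | 2-(methoxymethoxy)-1-[2,4,6-trihydroxy-3,5-bis(3-methylbut-2-enyl)phenyl]ethanone | COCOCC(=O)c1c(O)c(CC=C(C)C)c(O)c(CC=C(C)C)c1O | intermediate
13 | 1-(4-bromo-2-hydroxyphenyl)ethanone | CC(=O)c1ccc(Br)cc1O | starting material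
14 | acetone | CC(C)=O | starting material
15 | 7-bromo-2,2-dimethylchroman-4-one | CC1(C)CC(=O)c2ccc(Br)cc2O1 | intermediate
16 | 7-bromo-2,2-dimethylchroman-4-ol (racemic) | CC1(C)CC(O)c2ccc(Br)cc2O1 | intermediate
17 | 7-bromo-2,2-dimethyl-2H-chromene | CC1(C)C=Cc2ccc(Br)cc2O1 | intermediate
18 | 2,2-dimethyl-2H-chromene-7-carboxylic acid | CC1(C)C=Cc2ccc(C(=O)O)cc2O1 | intermediate
19 | 2,2-dimethyl-2H-chromene-7-carbonyl chloride | CC1(C)C=Cc2ccc(C(Cl)=O)cc2O1 | intermediate
20 | 1-(2,2-dimethyl-2H-chromen-7-yl)-2-(methoxymethoxy)-3-[2,4,6-trihydroxy-3,5-bis(3-methylbut-2-enyl)phenyl]propane-1,3-dione (racemic, labile centre) | COCOC(C(=O)c1ccc2c(c1)OC(C)(C)C=C2)C(=O)c1c(O)c(CC=C(C)C)c(O)c(CC=C(C)C)c1O | intermediate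
21 | 2-(2,2-dimethyl-2H-chromen-7-yl)-2,5,7-trihydroxy-3-(methoxymethoxy)-6,8-bis(3-methylbut-2-enyl)chroman-4-one (not isolated; mixture of racemic diastereomers) | COCOC1C(=O)c2c(O)c(CC=C(C)C)c(O)c(CC=C(C)C)c2OC1(O)c1ccc2c(c1)OC(C)(C)C=C2 | intermediate
22 | 2-(2,2-dimethyl-2H-chromen-7-yl)-5,7-dihydroxy-3-(methoxymethoxy)-6,8-bis(3-methylbut-2-enyl)-4H-chromen-4-one | CC(C)=CCc1c(O)c(CC=C(C)C)c2oc(-c3ccc4c(c3)OC(C)(C)C=C4)c(OCOC)c(=O)c2c1O | intermediate
23 | 2-(2,2-dimethyl-2H-chromen-7-yl)-3,5,7-trihydroxy-6,8-bis(3-methylbut-2-enyl)-4H-chromen-4-one (achiral) | CC(C)=CCc1c(O)c(CC=C(C)C)c2oc(-c3ccc4c(c3)OC(C)(C)C=C4)c(O)c(=O)c2c1O | target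

## Step count and uncertain steps

Total step count: 15. Longest linear sequence: 9 steps (steps 1, 2, 3, 4, 6, 7, 13, 14, 15); the B unit (steps 8 to 12) and ester 9 (step 5) are made in parallel.

Step 7 (key step). The most likely failure is slow addition of methoxide to the lactone carbonyl. The deprotonated pyrone is a vinylogous carboxylate and its carbonyl is shielded by the neighbouring prenyl group. On prolonged heating, retro-Claisen fragmentation of the polyketone, or the competing aldol closure of the terminal alkoxy-methylene onto the central ketone, could then overtake the Claisen folding. The fallback sets out from 9 and 2 and comes back at 12, and it moves the prenylation behind the ring formation. The dianion of commercial 4-hydroxy-6-methyl-2H-pyran-2-one F1 (LiN(iPr)2, THF, −78 °C) would be acylated with 9 to give 4-hydroxy-6-[3-(methoxymethoxy)-2-oxopropyl]-2H-pyran-2-one F2. Mg(OMe)2 in methanol would fold this unhindered pyrone, the substrate type for which the reaction is established, to 2-(methoxymethoxy)-1-(2,4,6-trihydroxyphenyl)ethanone F3. Two-fold C-prenylation of F3 with 2 in cold aqueous KOH, the classical way to 3,5-diprenyl acylphloroglucinols, would give 12. This gives up positional control of the prenylation, so O-alkylated and over-alkylated material would have to be separated.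

Step 13. The acid chloride may be captured by a phenoxide oxygen instead of by the enolate carbon. Acylation on an ortho oxygen can still be corrected by acyl migration, but acylation on the para oxygen or double acylation diverts material, and the crowded alpha-alkoxy enolate is the least accessible nucleophile of the polyanion. The fallback sets out from 12 and 19 and comes back at 22; it accepts O-acylation, makes it exhaustive and lets ring C close under base.
- Treating 12 with 19 (3.3 equiv, Et3N, DMAP, CH2Cl2) would give the tri-ester 2-[(methoxymethoxy)acetyl]-4,6-bis(3-methylbut-2-enyl)benzene-1,3,5-triyl tris(2,2-dimethyl-2H-chromene-7-carboxylate) F4.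
- DBU in pyridine at 90 °C would shift one ortho aroyl group to the alpha-carbon (Baker–Venkataraman rearrangement) and give the diketone 4-[3-(2,2-dimethyl-2H-chromen-7-yl)-2-(methoxymethoxy)-3-oxopropanoyl]-5-hydroxy-2,6-bis(3-methylbut-2-enyl)benzene-1,3-diyl bis(2,2-dimethyl-2H-chromene-7-carboxylate) F5.
- In the same flask the freed phenol would close onto the aryl ketone to give the hemiketal 2-(2,2-dimethyl-2H-chromen-7-yl)-2-hydroxy-3-(methoxymethoxy)-6,8-bis(3-methylbut-2-enyl)-4-oxochromane-5,7-diyl bis(2,2-dimethyl-2H-chromene-7-carboxylate) F6.
- E1cB loss of water would then give the flavone diester 2-(2,2-dimethyl-2H-chromen-7-yl)-3-(methoxymethoxy)-6,8-bis(3-methylbut-2-enyl)-4-oxo-4H-chromene-5,7-diyl bis(2,2-dimethyl-2H-chromene-7-carboxylate) F7.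
- Saponification with LiOH in degassed THF/H2O would free the 5- and 7-hydroxyls and give 22, with the two surplus aroyl groups recovered as acid 18.

This detour costs one more step and two further equivalents of 19. It also avoids the acidic ring closure of step 14, because the pyranone forms under base while the phenols next to the prenyl groups are esterified.

Step 3. The secondary, doubly flanked gamma-carbanion may act as a base towards the Weinreb amide, or acylation may occur on enolate oxygen, so that conversion to 6 stalls. The fallback sets out from 4 and comes back at 6. The same dianion would be added to acetaldehyde at −78 °C to give methyl 5-hydroxy-2,4-bis(3-methylbut-2-enyl)-3-oxohexanoate F8 (mixture of stereoisomers), and oxidation of the secondary alcohol with Dess–Martin periodinane (NaHCO3, CH2Cl2) would give 6. The aldol addition is less sensitive to hindrance and to proton transfer than the acylation.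

Step 6. Metalation of the methyl group next to the C5 prenyl group may be incomplete, or the carbanion may deprotonate ester 9 instead of adding to it, so that 7 is recovered. The fallback sets out from 6 and 9 and comes back at 12, and it avoids the pyrone at this stage and makes no compound outside the list (F0). The trianion of 6 (LiN(iPr)2, 4.2 equiv, THF, −78 → 0 °C) would be acylated at its terminal methyl carbon with 9 to give the triketo ester 11 directly. The crude material, whether it stays open or lactonises to 10 on work-up, would be folded with Mg(OMe)2 as in step 7 to give 12.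

Step 15. Under acid, the 5- or 7-hydroxyl may add to its neighbouring prenyl alkene (chroman ring closure), and the solvent may add to the chromene double bond, before the acetal is fully cleaved. The fallback sets out from 22 and comes back at 23 by masking the two phenols before the acid is applied.
- Pivaloyl chloride (Et3N, DMAP, CH2Cl2, rt → 40 °C) would convert 22 into 2-(2,2-dimethyl-2H-chromen-7-yl)-3-(methoxymethoxy)-6,8-bis(3-methylbut-2-enyl)-4-oxo-4H-chromene-5,7-diyl bis(2,2-dimethylpropanoate) F9.
- 2 M HCl in MeOH/THF at 40 °C would then remove the acetal and give 2-(2,2-dimethyl-2H-chromen-7-yl)-3-hydroxy-6,8-bis(3-methylbut-2-enyl)-4-oxo-4H-chromene-5,7-diyl bis(2,2-dimethylpropanoate) F10. Both phenolic oxygens next to the prenyl groups are still esterified there and cannot cyclise, and the hindered esters resist acidic methanolysis.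
- Saponification with LiOH in degassed THF/H2O would give 23.

## Further compounds

F1 | step 7 | 4-hydroxy-6-methyl-2H-pyran-2-one | Cc1cc(O)cc(=O)o1
F2 | step 7 | 4-hydroxy-6-[3-(methoxymethoxy)-2-oxopropyl]-2H-pyran-2-one | COCOCC(=O)Cc1cc(O)cc(=O)o1
F3 | step 7 | 2-(methoxymethoxy)-1-(2,4,6-trihydroxyphenyl)ethanone | COCOCC(=O)c1c(O)cc(O)cc1O
F4 | step 13 | 2-[(methoxymethoxy)acetyl]-4,6-bis(3-methylbut-2-enyl)benzene-1,3,5-triyl tris(2,2-dimethyl-2H-chromene-7-carboxylate) | COCOCC(=O)c1c(OC(=O)c2ccc3c(c2)OC(C)(C)C=C3)c(CC=C(C)C)c(OC(=O)c2ccc3c(c2)OC(C)(C)C=C3)c(CC=C(C)C)c1OC(=O)c1ccc2c(c1)OC(C)(C)C=C2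
F5 | step 13 | 4-[3-(2,2-dimethyl-2H-chromen-7-yl)-2-(methoxymethoxy)-3-oxopropanoyl]-5-hydroxy-2,6-bis(3-methylbut-2-enyl)benzene-1,3-diyl bis(2,2-dimethyl-2H-chromene-7-carboxylate) (not isolated; racemic, labile centre) | COCOC(C(=O)c1ccc2c(c1)OC(C)(C)C=C2)C(=O)c1c(O)c(CC=C(C)C)c(OC(=O)c2ccc3c(c2)OC(C)(C)C=C3)c(CC=C(C)C)c1OC(=O)c1ccc2c(c1)OC(C)(C)C=C2
F6 | step 13 | 2-(2,2-dimethyl-2H-chromen-7-yl)-2-hydroxy-3-(methoxymethoxy)-6,8-bis(3-methylbut-2-enyl)-4-oxochromane-5,7-diyl bis(2,2-dimethyl-2H-chromene-7-carboxylate) (not isolated; mixture of racemic diastereomers) | COCOC1C(=O)c2c(OC(=O)c3ccc4c(c3)OC(C)(C)C=C4)c(CC=C(C)C)c(OC(=O)c3ccc4c(c3)OC(C)(C)C=C4)c(CC=C(C)C)c2OC1(O)c1ccc2c(c1)OC(C)(C)C=C2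
F7 | step 13 | 2-(2,2-dimethyl-2H-chromen-7-yl)-3-(methoxymethoxy)-6,8-bis(3-methylbut-2-enyl)-4-oxo-4H-chromene-5,7-diyl bis(2,2-dimethyl-2H-chromene-7-carboxylate) | COCOc1c(-c2ccc3c(c2)OC(C)(C)C=C3)oc2c(CC=C(C)C)c(OC(=O)c3ccc4c(c3)OC(C)(C)C=C4)c(CC=C(C)C)c(OC(=O)c3ccc4c(c3)OC(C)(C)C=C4)c2c1=O
F8 | step 3 | methyl 5-hydroxy-2,4-bis(3-methylbut-2-enyl)-3-oxohexanoate (mixture of stereoisomers) | COC(=O)C(CC=C(C)C)C(=O)C(CC=C(C)C)C(C)O
F0 | step 6 | none | none
F9 | step 15 | 2-(2,2-dimethyl-2H-chromen-7-yl)-3-(methoxymethoxy)-6,8-bis(3-methylbut-2-enyl)-4-oxo-4H-chromene-5,7-diyl bis(2,2-dimethylpropanoate) | COCOc1c(-c2ccc3c(c2)OC(C)(C)C=C3)oc2c(CC=C(C)C)c(OC(=O)C(C)(C)C)c(CC=C(C)C)c(OC(=O)C(C)(C)C)c2c1=O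
F10 | step 15 | 2-(2,2-dimethyl-2H-chromen-7-yl)-3-hydroxy-6,8-bis(3-methylbut-2-enyl)-4-oxo-4H-chromene-5,7-diyl bis(2,2-dimethylpropanoate) | Oc1c(-c2ccc3c(c2)OC(C)(C)C=C3)oc2c(CC=C(C)C)c(OC(=O)C(C)(C)C)c(CC=C(C)C)c(OC(=O)C(C)(C)C)c2c1=O
A1 | alternative 1 | 2,4-bis(3-methylbut-2-enyl)benzene-1,3,5-triol | CC(C)=CCc1c(O)cc(O)c(CC=C(C)C)c1O
A2 | alternative 1 | ethyl 3-(2,2-dimethyl-2H-chromen-7-yl)-2-(methoxymethoxy)-3-oxopropanoate (racemic, labile centre) | CCOC(=O)C(OCOC)C(=O)c1ccc2c(c1)OC(C)(C)C=C2
A3 | alternative 1 | 3-O-(methoxymethyl) derivative of the target (identical with 22) | CC(C)=CCc1c(O)c(CC=C(C)C)c2oc(-c3ccc4c(c3)OC(C)(C)C=C4)c(OCOC)c(=O)c2c1O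
A4 | alternative 2 | 2-(3-methylbut-2-enyl)-3-(triisopropylsilyloxy)cyclobut-2-en-1-one | CC(C)=CCC1=C(O[Si](C(C)C)(C(C)C)C(C)C)CC1=O
A5 | alternative 2 | triisopropyl[(5-methylhex-4-en-1-yn-1-yl)oxy]silane | CC(C)=CCC#CO[Si](C(C)C)(C(C)C)C(C)C
A6 | alternative 2 | 2,4-bis(3-methylbut-2-enyl)-3,5-bis(triisopropylsilyloxy)phenol | CC(C)=CCc1c(O)cc(O[Si](C(C)C)(C(C)C)C(C)C)c(CC=C(C)C)c1O[Si](C(C)C)(C(C)C)C(C)C
A7 | alternative 3 | 1-[2-hydroxy-4,6-bis(methoxymethoxy)-3,5-bis(3-methylbut-2-enyl)phenyl]-2-(methoxymethoxy)ethanone | COCOCC(=O)c1c(O)c(CC=C(C)C)c(OCOC)c(CC=C(C)C)c1OCOC
A8 | alternative 3 | carbon monoxide | [C-]#[O+]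
A9 | alternative 3 | 1-(2,2-dimethyl-2H-chromen-7-yl)-3-[2-hydroxy-4,6-bis(methoxymethoxy)-3,5-bis(3-methylbut-2-enyl)phenyl]-2-(methoxymethoxy)propane-1,3-dione (racemic, labile centre) | COCOC(C(=O)c1ccc2c(c1)OC(C)(C)C=C2)C(=O)c1c(O)c(CC=C(C)C)c(OCOC)c(CC=C(C)C)c1OCOC
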